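## Retrosynthetic overview

1. Target (3S,5S, the 1,3-anti diol) ⇐ cleavage of four Si–O bonds in a trans-4,6-disubstituted 2,2-diisopropyl-1,3,2-dioxasilinane. This temporary ring is the only ring formed in the route; both benzene rings are bought.
2. Dioxasilinane ⇐ β-(hydridosilyloxy) ketone by internal 1,3-anti hydride delivery (sets C3) ⇐ E-enone + iPr2Si(H)OH by enantioselective C5–O bond formation (oxa-Michael, sets C5). This is the key disconnection.
3. E-enone ⇐ C4=C5 aldol condensation of O-silyl zingerone with O-silyl 3-(syringyl)propanal.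
4. Aldehyde ⇐ 4-allyl-2,6-dimethoxyphenol (silylation, anti-Markovnikov hydration, oxidation); ketone ⇐ zingerone (silylation).

Conventions: TBS = tert-butyldimethylsilyl, TBSO = its silyloxy group. C1 is the benzylic carbon of the 4-hydroxy-3-methoxyphenyl (guaiacyl) arm and C7 that of the 4-hydroxy-3,5-dimethoxyphenyl (syringyl) arm.

Assumption 1: diisopropylsilanol, iPr2Si(H)OH, is not a catalogue reagent; it is made beforehand in one operation from commercial chlorodiisopropylsilane (H2O, NaHCO3, Et2O, 0 °C) and is treated as a reagent, not as a route step.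

Assumption 2: the quinidine-derived amine catalyst is taken to give the 5S adduct; if the sense of induction proves opposite, its quinine-derived pseudoenantiomer is used with no other change.

## Route

Step 1

Reactants: 1 zingerone [4-(4-hydroxy-3-methoxyphenyl)butan-2-one]

Product: 2 4-[4-(tert-butyldimethylsilyloxy)-3-methoxyphenyl]butan-2-one

Conditions: TBSCl (1.2 equiv), imidazole (2 equiv), DMF, 25 °C

Reagents that add atoms: tert-butyldimethylsilyl chloride, CC(C)(C)[Si](C)(C)Cl

Why: Imidazole-promoted O-silylation (silyl ether protection) masks the only acidic group so that step 5 can form the kinetic ketone enolate cleanly; the ketone is untouched.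

Step 2

Reactants: 3 4-allyl-2,6-dimethoxyphenol

Product: 4 tert-butyl(4-allyl-2,6-dimethoxyphenoxy)dimethylsilane

Conditions: TBSCl (1.3 equiv), imidazole (2.5 equiv), DMF, 40 °C

Reagents that add atoms: tert-butyldimethylsilyl chloride, CC(C)(C)[Si](C)(C)Cl

Why: The same phenol O-silylation; imidazole in DMF silylates even this di-ortho-substituted phenol and leaves the allyl group alone.

Step 3

Reactants: 4 tert-butyl(4-allyl-2,6-dimethoxyphenoxy)dimethylsilane

Product: 6 3-[4-(TBSO)-3,5-dimethoxyphenyl]propan-1-ol, via B-alkyl-9-BBN adduct 5 (not isolated)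

Conditions: 9-borabicyclo[3.3.1]nonane (9-BBN, 1.2 equiv), THF, 0 → 25 °C; then aq. NaOAc, 30 % H2O2, 0 → 25 °C

Reagents that add atoms: hydrogen peroxide, OO

Why: Brown hydroboration–oxidation: the bulky borane places boron on the terminal carbon (anti-Markovnikov), and acetate-buffered peroxide turns C–B into C–OH without hydrolysing the base-labile aryl silyl ether.

Step 4

Reactants: 6 3-[4-(TBSO)-3,5-dimethoxyphenyl]propan-1-ol

Product: 7 3-[4-(TBSO)-3,5-dimethoxyphenyl]propanal

Conditions: Dess–Martin periodinane (1.2 equiv), CH2Cl2, 0 → 25 °C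

Reagents that add atoms: none

Why: Dess–Martin oxidation of a primary alcohol stops at the aldehyde under near-neutral conditions that the aryl silyl ether and the electron-rich ring tolerate.

Step 5

Reactants: 2 4-[4-(TBSO)-3-methoxyphenyl]butan-2-one; 7 3-[4-(TBSO)-3,5-dimethoxyphenyl]propanal

Product: 10 (E)-1-[4-(TBSO)-3-methoxyphenyl]-7-[4-(TBSO)-3,5-dimethoxyphenyl]hept-4-en-3-one, via aldol adduct 8 (not isolated), via aldol mesylate 9 (not isolated)

Conditions: LiN(iPr)2 (commercial solution, 1.1 equiv), THF, −78 °C; then 7, −78 °C; then MsCl (2.5 equiv), Et3N (5 equiv), −78 → 25 °C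

Reagents that add atoms: none

Why: Directed aldol condensation: LiN(iPr)2 at −78 °C gives the kinetic methyl-side enolate of 2, which adds to 7, and mesylation of the aldolate followed by E1cB elimination gives the conjugated enone with the thermodynamically favoured E geometry.

Step 6

Reactants: 10 (E)-1-[4-(TBSO)-3-methoxyphenyl]-7-[4-(TBSO)-3,5-dimethoxyphenyl]hept-4-en-3-one

Product: 13 (3S,5S)-1-(4-hydroxy-3-methoxyphenyl)-7-(4-hydroxy-3,5-dimethoxyphenyl)heptane-3,5-diol, via silyloxy ketone 11 (not isolated), via dioxasilinane 12 (not isolated)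

Conditions: iPr2Si(H)OH (3 equiv), 9-amino(9-deoxy)epiquinidine (10 mol %), CF3CO2H (20 mol %), toluene (1 M), 0 → 25 °C; then SnCl4 (0.5 equiv), CH2Cl2, −78 °C; then Bu4NF (5 equiv), AcOH (5 equiv), THF, 0 → 25 °C

Reagents that add atoms: diisopropylsilanol, CC(C)[SiH](O)C(C)C

Why: Proposed new method: an iminium-catalysed enantioselective oxa-Michael addition of a hydridosilanol, in which the primary amine of the cinchona catalyst condenses with the ketone of 10 to give an α,β-unsaturated iminium ion, the protonated quinuclidine hydrogen-bonds the acidic Si–OH (acidity close to that of a hydroperoxide) and delivers its oxygen to the Si face of C5, and enamine hydrolysis releases 11 with the C5–O bond and the 5S centre in place; the closest known reaction type is the addition of hydrogen peroxide and alkyl hydroperoxides to aliphatic enones with the same amine salts, where a silanol (least of all one carrying Si–H) has not been used; the Si–H group then serves, in the same flask, the known SnCl4-triggered intramolecular hydrosilylation of β-(hydridosilyloxy) ketones, whose chair-like six-membered transition state with external Lewis-acid activation gives the 1,3-anti relationship (3S), closes dioxasilinane 12 and makes the reversible oxa-Michael adduct irreversible, before buffered fluoride cleaves all four Si–O bonds.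

## Compound list

```
1 | zingerone, 4-(4-hydroxy-3-methoxyphenyl)butan-2-one | CC(=O)CCc1ccc(O)c(OC)c1 | starting material
2 | 4-[4-(tert-butyldimethylsilyloxy)-3-methoxyphenyl]butan-2-one | CC(=O)CCc1ccc(O[Si](C)(C)C(C)(C)C)c(OC)c1 | intermediate
3 | 4-allyl-2,6-dimethoxyphenol | C=CCc1cc(OC)c(O)c(OC)c1 | starting material
4 | tert-butyl(4-allyl-2,6-dimethoxyphenoxy)dimethylsilane | C=CCc1cc(OC)c(O[Si](C)(C)C(C)(C)C)c(OC)c1 | intermediate
5 | B-{3-[4-(TBSO)-3,5-dimethoxyphenyl]propyl}-9-borabicyclo[3.3.1]nonane (formed in the flask, not isolated) | COc1cc(CCCB2C3CCCC2CCC3)cc(OC)c1O[Si](C)(C)C(C)(C)C | intermediate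
6 | 3-[4-(TBSO)-3,5-dimethoxyphenyl]propan-1-ol | OCCCc1cc(OC)c(O[Si](C)(C)C(C)(C)C)c(OC)c1 | intermediate
7 | 3-[4-(TBSO)-3,5-dimethoxyphenyl]propanal | O=CCCc1cc(OC)c(O[Si](C)(C)C(C)(C)C)c(OC)c1 | intermediate
8 | racemic 5-hydroxy-1-[4-(TBSO)-3-methoxyphenyl]-7-[4-(TBSO)-3,5-dimethoxyphenyl]heptan-3-one (present as its lithium alkoxide, not isolated) | COc1cc(CCC(=O)CC(O)CCc2cc(OC)c(O[Si](C)(C)C(C)(C)C)c(OC)c2)ccc1O[Si](C)(C)C(C)(C)C | intermediate
9 | racemic 5-(methanesulfonyloxy)-1-[4-(TBSO)-3-methoxyphenyl]-7-[4-(TBSO)-3,5-dimethoxyphenyl]heptan-3-one (not isolated) | COc1cc(CCC(=O)CC(OS(C)(=O)=O)CCc2cc(OC)c(O[Si](C)(C)C(C)(C)C)c(OC)c2)ccc1O[Si](C)(C)C(C)(C)C | intermediate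
10 | (E)-1-[4-(TBSO)-3-methoxyphenyl]-7-[4-(TBSO)-3,5-dimethoxyphenyl]hept-4-en-3-one | COc1cc(CCC(=O)/C=C/CCc2cc(OC)c(O[Si](C)(C)C(C)(C)C)c(OC)c2)ccc1O[Si](C)(C)C(C)(C)C | intermediate
11 | (5S)-5-[di(propan-2-yl)silyloxy]-1-[4-(TBSO)-3-methoxyphenyl]-7-[4-(TBSO)-3,5-dimethoxyphenyl]heptan-3-one (not isolated) | COc1cc(CCC(=O)C[C@@H](O[SiH](C(C)C)C(C)C)CCc2cc(OC)c(O[Si](C)(C)C(C)(C)C)c(OC)c2)ccc1O[Si](C)(C)C(C)(C)C | intermediate
12 | (4S,6S)-4-{2-[4-(TBSO)-3-methoxyphenyl]ethyl}-6-{2-[4-(TBSO)-3,5-dimethoxyphenyl]ethyl}-2,2-di(propan-2-yl)-1,3,2-dioxasilinane (trans, not isolated) | COc1cc(CC[C@H]2C[C@H](CCc3cc(OC)c(O[Si](C)(C)C(C)(C)C)c(OC)c3)O[Si](C(C)C)(C(C)C)O2)ccc1O[Si](C)(C)C(C)(C)C | intermediate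
13 | (3S,5S)-1-(4-hydroxy-3-methoxyphenyl)-7-(4-hydroxy-3,5-dimethoxyphenyl)heptane-3,5-diol (CNP0317264.1) | COc1cc(CC[C@H](O)C[C@@H](O)CCc2cc(OC)c(O)c(OC)c2)ccc1O | target
```

## Step count and risks

Total step count: 6 (the one-operation preparation of the silanol reagent is not counted).
Longest linear sequence: 5 steps (3 → 4 → 6 → 7 → 10 → 13).

Three steps most likely to fail:

**Step 6 (the new oxa-Michael / hydride-delivery cascade), the most likely to fail.** Weak points:
- The silanol may be too poor a nucleophile, or the addition may stop at an unfavourable equilibrium (retro-oxa-Michael) before SnCl4 is added.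
- The Si–H group might reduce the catalyst-bound iminium ion and deactivate the amine.
- The silanol may self-condense to the disiloxane.
- The level and sense of induction are untested.

The fallback uses known chemistry only, still forms the C5–O bond enantioselectively, sets out from 10 and comes back at 13. Amine-salt-catalysed asymmetric hydroperoxidation of 10 [9-amino(9-deoxy)epiquinidine (10 mol %), CF3CO2H (20 mol %), 50 % aq. H2O2, dioxane, 30 °C] gives the cyclic peroxyhemiketal, the (5S)-1,2-dioxolan-3-ol F1. P(OEt)3 (THF, 25 °C) reduces its O–O bond to the (5S)-β-hydroxy ketone F2. Evans–Saksena reduction with Me4NBH(OAc)3 (MeCN/AcOH, −35 °C) delivers hydride internally and gives the anti-diol bis-silyl ether F3. Bu4NF/AcOH (THF, 25 °C) then gives 13.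

**Step 5 (one-flask aldol addition / mesylation / elimination).** Weak points:
- Proton transfer from the enolisable aldehyde 7 to the enolate.
- Retro-aldol of the lithium aldolate during the in-flask mesylation.
- Consumption of MsCl by the liberated diisopropylamine.

The fallback replaces the aldol by an olefination under neutral conditions, sets out from 2 and comes back at 10. LiN(iPr)2 then Me3SiCl (THF, −78 °C) gives the kinetic trimethylsilyl enol ether F4. N-Bromosuccinimide (THF, −78 → 0 °C) gives the bromomethyl ketone F5. PPh3 (toluene, 25 °C) gives the phosphonium bromide F6, and aq. Na2CO3/CH2Cl2 gives the acyl-stabilised ylide F7. Wittig reaction of this ylide with 7 (toluene, 80 °C) gives the E-enone 10 without any enolate.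

**Step 3 (hydroboration–oxidation next to a base-labile aryl silyl ether).** Weak points:
- Buffered peroxide may oxidise the B-alkyl-9-BBN adduct sluggishly, while stronger base strips the aryl silyl ether.
- Cyclooctanediol may co-elute with 6.

The fallback reverses the order of protection so that alkaline peroxide can be used freely; it sets out from 3 and comes back at 6. Hydroboration of unprotected 3 with 9-BBN (2.2 equiv, THF, 25 °C) gives the bis-boron adduct F8, which is not isolated. 3 M NaOH/30 % H2O2 gives 3-(4-hydroxy-3,5-dimethoxyphenyl)propan-1-ol F9. TBSCl (2.4 equiv)/imidazole/DMF gives the bis-silyl ether F10. Pyridinium p-toluenesulfonate in MeOH (25 °C) removes only the primary alkyl silyl ether and gives 6.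

## Further compounds

```
F1 | step 6 | (5S)-3-{2-[4-(TBSO)-3-methoxyphenyl]ethyl}-5-{2-[4-(TBSO)-3,5-dimethoxyphenyl]ethyl}-1,2-dioxolan-3-ol (anomer mixture at C3 of the dioxolane) | COc1cc(CCC2(O)C[C@H](CCc3cc(OC)c(O[Si](C)(C)C(C)(C)C)c(OC)c3)OO2)ccc1O[Si](C)(C)C(C)(C)C
F2 | step 6 | (5S)-5-hydroxy-1-[4-(TBSO)-3-methoxyphenyl]-7-[4-(TBSO)-3,5-dimethoxyphenyl]heptan-3-one | COc1cc(CCC(=O)C[C@@H](O)CCc2cc(OC)c(O[Si](C)(C)C(C)(C)C)c(OC)c2)ccc1O[Si](C)(C)C(C)(C)C
F3 | step 6 | (3S,5S)-1-[4-(TBSO)-3-methoxyphenyl]-7-[4-(TBSO)-3,5-dimethoxyphenyl]heptane-3,5-diol | COc1cc(CC[C@H](O)C[C@@H](O)CCc2cc(OC)c(O[Si](C)(C)C(C)(C)C)c(OC)c2)ccc1O[Si](C)(C)C(C)(C)C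
F4 | step 5 | tert-butyl{2-methoxy-4-[3-(trimethylsilyloxy)but-3-en-1-yl]phenoxy}dimethylsilane | C=C(O[Si](C)(C)C)CCc1ccc(O[Si](C)(C)C(C)(C)C)c(OC)c1
F5 | step 5 | 1-bromo-4-[4-(TBSO)-3-methoxyphenyl]butan-2-one | BrCC(=O)CCc1ccc(O[Si](C)(C)C(C)(C)C)c(OC)c1
F6 | step 5 | {4-[4-(TBSO)-3-methoxyphenyl]-2-oxobutyl}triphenylphosphonium bromide | [Br-].O=C(C[P+](c1ccccc1)(c1ccccc1)c1ccccc1)CCc1ccc(O[Si](C)(C)C(C)(C)C)c(OC)c1
F7 | step 5 | 4-[4-(TBSO)-3-methoxyphenyl]-1-(triphenylphosphoranylidene)butan-2-one | O=C(C=P(c1ccccc1)(c1ccccc1)c1ccccc1)CCc1ccc(O[Si](C)(C)C(C)(C)C)c(OC)c1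
F8 | step 3 | B-{3-[4-(9-borabicyclo[3.3.1]nonan-9-yloxy)-3,5-dimethoxyphenyl]propyl}-9-borabicyclo[3.3.1]nonane | COc1cc(CCCB2C3CCCC2CCC3)cc(OC)c1OB1C2CCCC1CCC2
F9 | step 3 | 3-(4-hydroxy-3,5-dimethoxyphenyl)propan-1-ol | OCCCc1cc(OC)c(O)c(OC)c1
F10 | step 3 | tert-butyl{3-[4-(TBSO)-3,5-dimethoxyphenyl]propoxy}dimethylsilane | CC(C)(C)[Si](C)(C)OCCCc1cc(OC)c(O[Si](C)(C)C(C)(C)C)c(OC)c1
```
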